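(The numbers in the tables stem from a simulated flask for substances that don't exist, and the scatter is random.)

- At 2.5 d we read Tuesday's flask and must choose what to do with it for 30 h more.

| setting | Tuesday's | Wednesday's | flask |
|---|---|---|---|
| Q | 0.067 M | 0.10 M | 0.067 M |
| D | 0.067 M | 0.067 M | 0.0670 M |
| X | 2.9 mM | 2.9 mM | 2.9 mM |
| temperature | 100 °C | 95 °C | 100 °C |
| remark | the very flask that is asked about, followed so far | run made earlier |  |
| time |  |  | 2.5 d |

Tuesday's run (percent of the Q charged)

| time / h | J / % | Q / % |
|---|---|---|
| 4.00 | 4 | 71 |
| 12.0 | 11 | 43 |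
| 20.0 | 15 | 30 |
| 30.0 | 19 | 24 |
| 50.0 | 19 | 17 |

Wednesday's run (percent of the Q charged)

| time / d | J / % | Q / % |
|---|---|---|
| 0.208 | 0 | 75 |
| 0.417 | 2 | 57 |
| 0.625 | 8 | 46 |
| 1.25 | 14 | 28 |
| 2.50 | 15 | 15 |

(scatter of a reading: 1.5 percentage points)

* J, in percent of the Q first charged, at 2.5 d
* the remedy with the largest gain of J, or "none" below 2 percentage points (autumn / midnight / noon / spring / none)
* J present, with what was taken out counted in, in percent of the Q first charged, after noon
* J present, with what was taken out counted in, in percent of the Q first charged, after spring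

- autumn: at 2.5 d add X, 50.0 % of the amount charged, then wait 30 h
- midnight: change nothing and wait 30 h more
- noon: at 2.5 d take out 90 % of the J then present, then wait 30 h
- spring: at 2.5 d raise the temperature by 25 K, then wait 30 h

- J that was removed still counts
- additions bring no volume worth counting

- Which numbers must be known well? X and D stood at the same charges in both runs, so the readings give no number for them, nor for autumn.
- The charge of Q seems minor. Wednesday's run held more Q and ran cooler, yet Q at 1.25 d reads 28 % against 30 % at 20.0 h on Tuesday, and J reads 14 % against 15 %.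
- We read that lag as temperature. 5.00 K stretches time by 1.50.
- Over the 25 K of spring, that stretch taken 5 times is 7.59. This is the heat clock, the hours at the old temperature worth one hour after the rise, an Arrhenius acceleration factor.
- The time of reading matters little. We replace J's bent curve by its mean slope over Wednesday's last 30 h. That rise of 1 percentage point becomes 1.5 points at Tuesday's temperature.
- So the 10.0 h after Tuesday's last reading bring J to 19.5 %.
- The mean slope is the weak number. A difference of two readings scatters by 2.1 points, more than the rise itself, and the heat clock multiplies that error too.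
- We still commit: midnight gains 1.5 points, spring gains 11 points, and J after spring is 30.9 %.
- The forecast gave J 19.5 % now, autumn as best, 20 % after noon and 21 % after spring, holding that “Heating only speeds the trace of living catalyst”. Our spring figure stands higher.
- The flask gives J 19.8 % now, and spring is best: it gains 16 points, against 9.7 points for noon, 8.8 points for autumn and 2.1 points for midnight. J stands at 29.5 % after noon and 35.8 % after spring.

    X → E (k = 0.00210 /min, Ea = 110 kJ/mol)
    Z + X ⇌ G + X, rate k2*[X]*[Z] forward; the back reaction follows from the equilibrium constant (K = 0.340, k = 0.200 /M/min, Ea = 94.0 kJ/mol, ΔH = −45.0 kJ/mol)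
    Q ⇌ J (K = 10.0, k = 1.50 × 10⁻⁴ /min, Ea = 127 kJ/mol, ΔH = −23.0 kJ/mol)
    J ⇌ Z (K = 0.710, k = 0.00360 /min, Ea = 118 kJ/mol, ΔH = 10.0 kJ/mol)
    G ⇌ Q (k = 4.70 × 10⁻⁴ /min, Ea = 129 kJ/mol)
    Q + D → L (k = 9.40 × 10⁻⁴ /M/min, Ea = 112 kJ/mol)
    (constants at 100 °C)

- In this flask, midnight's gain times the heat clock is 16 points, and spring's gain is 16 points. Our heat clock, itself read from scattered readings, reckons a neighbour flask kept at 125 °C for 2.5 d as 19.0 d at Tuesday's temperature. It holds J 35.9 % and Q 4.94 %. Tuesday's flask, left alone, holds J 35.7 % and Q 4.80 % at 25.0 d.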